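The chalcone is disconnected between the enone β-carbon and C1 of the 4-hydroxyphenyl B ring. A Mizoroki–Heck arylation joins unprotected 4-iodophenol to a fully elaborated ring-A aryl vinyl ketone, forging this bond and the E-alkene in one operation. The step exploits the unsubstituted, carbonyl-polarised terminal CH2 of the acryloyl group on C1′ of ring A, which outcompetes the 1,1-disubstituted isopropenyl alkene (C3″=C4″) of the side chain. The precursor is the 2′,4′-bis-MOM vinyl ketone, built on symmetric 5-methoxyresorcinol by two directed lithiations. Its (R)-carbinol C2″ comes from Shi epoxidation of the C3′-prenyl group and aluminium-amide isomerisation.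

Key step: step 6

Remark on the chemistry: CIP analysis of the target gives (R) at the carbinol carbon C2″ (O > isopropenyl C > CH2Ar > H). Locants 1′–6′ denote ring A, 1″–4″ the side chain, and α/β the enone carbons.

Step 1
Reactants: 1 5-methoxyresorcinol (3,5-dihydroxyanisole)
Product: 2 1-methoxy-3,5-bis(methoxymethoxy)benzene
Conditions: MOMCl (2.5 equiv), i-Pr2NEt (3 equiv), CH2Cl2, 0 °C to rt
Reagents that add atoms: chloromethyl methyl ether (MOMCl), COCCl
Why: O-alkylation of both equivalent phenols by the reactive α-chloro ether (MOM acetal protection) should be clean, and the MOM groups later act as directing groups for both lithiations.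

Step 2
Reactants: 2 1-methoxy-3,5-bis(methoxymethoxy)benzene; 3 prenyl bromide (1-bromo-3-methylbut-2-ene)
Product: 5 5-methoxy-1,3-bis(methoxymethoxy)-2-(3-methylbut-2-en-1-yl)benzene, via aryllithium 4 (not isolated)
Conditions: n-BuLi (1.1 equiv), THF, 0 °C to rt; then 3, −78 °C to rt
Reagents that add atoms: none
Why: Directed ortho-metalation should occur at the C–H flanked by the two chelating OMOM groups (cooperative 1,3-effect, MOM a stronger director than OMe), and the aryllithium is alkylated by SN2 at the primary allylic bromide to give a symmetric arene.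

Step 3
Reactants: 5 5-methoxy-1,3-bis(methoxymethoxy)-2-(3-methylbut-2-en-1-yl)benzene
Product: 6 (3R)-3-{[4-methoxy-2,6-bis(methoxymethoxy)phenyl]methyl}-2,2-dimethyloxirane
Conditions: D-fructose-derived Shi ketone (30 mol %), Oxone, K2CO3, n-Bu4NHSO4 (cat.), MeCN–CH2(OMe)2 / aq. Na2B4O7–Na2EDTA buffer, 0 °C
Reagents that add atoms: Oxone (active component potassium peroxymonosulfate, KHSO5), [K+].[O-]S(=O)(=O)OO
Why: In the Shi asymmetric epoxidation the chiral dioxirane meets the trisubstituted alkene through the spiro transition state on the face that gives (R) at the CH carbon (same sense as the R,R-epoxides of trans alkenes), which sets the only stereocentre while the MOM ethers are stable at the buffered basic pH.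

Step 4
Reactants: 6 (3R)-3-{[4-methoxy-2,6-bis(methoxymethoxy)phenyl]methyl}-2,2-dimethyloxirane
Product: 8 (2R)-1-[4-methoxy-2,6-bis(methoxymethoxy)phenyl]-3-methylbut-3-en-2-ol, via diethylaluminium alkoxide 7 (not isolated)
Conditions: Et2Al(TMP) (3 equiv; from 2,2,6,6-tetramethylpiperidine, n-BuLi, Et2AlCl, toluene, 0 °C), toluene, 0 °C to rt; aq. Rochelle salt
Reagents that add atoms: none
Why: In the aluminium amide-mediated epoxide-to-allylic alcohol isomerisation, aluminium binds the oxirane oxygen, the tertiary C–O bond breaks and the amide removes a methyl proton in a syn cyclic transition state, so the C2″–O bond is never broken and (R) is retained at a temperature that excludes hydride-transfer racemisation.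

Step 5
Reactants: 8 (2R)-1-[4-methoxy-2,6-bis(methoxymethoxy)phenyl]-3-methylbut-3-en-2-ol; 9 N-methoxy-N-methylacrylamide
Product: 12 1-{3-[(2R)-2-hydroxy-3-methylbut-3-en-1-yl]-6-methoxy-2,4-bis(methoxymethoxy)phenyl}prop-2-en-1-one, via O,C-dilithio species 10 (not isolated), via lithium hemiaminal adduct 11 (not isolated)
Conditions: n-BuLi (2.3 equiv), THF, −78 to 0 °C; 9, −78 °C; inverse quench into cold 1 M aq. HCl–Et2O
Reagents that add atoms: none
Why: After alkoxide formation a second directed ortho-metalation can only hit one of the two equivalent ring C–H positions (each between OMOM and OMe), and the Weinreb ketone synthesis stops at the chelated tetrahedral adduct, whose cold acidic quench releases the vinyl ketone while the liberated hydroxylamine stays protonated and cannot add back.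

Step 6
Reactants: 12 1-{3-[(2R)-2-hydroxy-3-methylbut-3-en-1-yl]-6-methoxy-2,4-bis(methoxymethoxy)phenyl}prop-2-en-1-one; 13 4-iodophenol
Product: 14 (2E)-1-{3-[(2R)-2-hydroxy-3-methylbut-3-en-1-yl]-6-methoxy-2,4-bis(methoxymethoxy)phenyl}-3-(4-hydroxyphenyl)prop-2-en-1-one
Conditions: Pd(OAc)2 (5 mol %), n-Bu4NCl, NaHCO3, DMF, 45 °C, Ar, trace BHT; 13 (1.05 equiv)
Reagents that add atoms: none
Why: Pd(0) formed in situ inserts into the C–I bond of 13, the arylpalladium species binds the acryloyl alkene of 12, and syn-migratory insertion places the aryl group on the terminal CH2 (the future Cβ) and palladium on Cα, after which bond rotation and syn β-hydride elimination release the enone and NaHCO3 takes up HI to regenerate Pd(0). The closest known reaction type is the Mizoroki–Heck arylation of aryl vinyl ketones with aryl iodides under ligand-free phase-transfer (Jeffery) conditions, an established entry to chalcones that tolerates free phenols. No ring is closed and no stereocentre is made; the E geometry follows from the less eclipsed conformer in the syn β-hydride elimination, and the remote (R)-carbinol C2″ is not involved. The step needs regioselectivity (Cβ over Cα) and chemoselectivity between two terminal alkenes: the carbonyl polarises the monosubstituted acryloyl alkene and leaves its CH2 unhindered, whereas the isopropenyl alkene is 1,1-disubstituted, electronically neutral and shielded by the carbinol and the flanking OMOM groups, and 13 is kept near one equivalent. The 2′-O-MOM group blocks 6-endo oxa-Michael closure to a chromanone or flavanone, the weak base and low temperature hold back polymerisation, and any phenoxide oxa-Michael adduct is reversible and drains into the irreversible coupling.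

Step 7
Reactants: 14 (2E)-1-{3-[(2R)-2-hydroxy-3-methylbut-3-en-1-yl]-6-methoxy-2,4-bis(methoxymethoxy)phenyl}-3-(4-hydroxyphenyl)prop-2-en-1-one
Product: 16 (2E)-1-{2,4-dihydroxy-3-[(2R)-2-hydroxy-3-methylbut-3-en-1-yl]-6-methoxyphenyl}-3-(4-hydroxyphenyl)prop-2-en-1-one, via 4′-O-MOM chalcone 15 (not isolated)
Conditions: 3 M aq. HCl, MeOH, rt
Reagents that add atoms: none
Why: Acid-catalysed acetal solvolysis (transacetalisation to methanol) removes first the carbonyl-assisted 2′-O-MOM and then the 4′-O-MOM group at room temperature, where flavanone closure and ionisation of the secondary allylic alcohol should be slow, so C2″ stays (R).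

Compound list
1 | 5-methoxyresorcinol | COc1cc(O)cc(O)c1 | starting material
2 | 1-methoxy-3,5-bis(methoxymethoxy)benzene | COCOc1cc(OC)cc(OCOC)c1 | intermediate
3 | prenyl bromide (1-bromo-3-methylbut-2-ene) | CC(C)=CCBr | starting material
4 | [4-methoxy-2,6-bis(methoxymethoxy)phenyl]lithium | [Li]c1c(OCOC)cc(OC)cc1OCOC | intermediate
5 | 5-methoxy-1,3-bis(methoxymethoxy)-2-(3-methylbut-2-en-1-yl)benzene | CC(C)=CCc1c(OCOC)cc(OC)cc1OCOC | intermediate
6 | (3R)-3-{[4-methoxy-2,6-bis(methoxymethoxy)phenyl]methyl}-2,2-dimethyloxirane | CC1(C)O[C@@H]1Cc1c(OCOC)cc(OC)cc1OCOC | intermediate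
7 | diethylaluminium (2R)-1-[4-methoxy-2,6-bis(methoxymethoxy)phenyl]-3-methylbut-3-en-2-olate | C=C(C)[C@H](O[Al](CC)CC)Cc1c(OCOC)cc(OC)cc1OCOC | intermediate
8 | (2R)-1-[4-methoxy-2,6-bis(methoxymethoxy)phenyl]-3-methylbut-3-en-2-ol | C=C(C)[C@H](O)Cc1c(OCOC)cc(OC)cc1OCOC | intermediate
9 | N-methoxy-N-methylacrylamide | C=CC(=O)N(C)OC | starting material
10 | O,C-dilithio derivative of 8 (lithium alkoxide; aryl C–Li between OMOM and OMe) | C=C(C)[C@H](O[Li])Cc1c(OCOC)cc(OC)c([Li])c1OCOC | intermediate
11 | dilithium tetrahedral adduct of 10 and 9 (hemiaminal carbon unassigned) | C=C(C)[C@H](O[Li])Cc1c(OCOC)cc(OC)c(C(O[Li])(C=C)N(C)OC)c1OCOC | intermediate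
12 | 1-{3-[(2R)-2-hydroxy-3-methylbut-3-en-1-yl]-6-methoxy-2,4-bis(methoxymethoxy)phenyl}prop-2-en-1-one | C=C(C)[C@H](O)Cc1c(OCOC)cc(OC)c(C(=O)C=C)c1OCOC | intermediate
13 | 4-iodophenol | Oc1ccc(I)cc1 | starting material
14 | (2E)-1-{3-[(2R)-2-hydroxy-3-methylbut-3-en-1-yl]-6-methoxy-2,4-bis(methoxymethoxy)phenyl}-3-(4-hydroxyphenyl)prop-2-en-1-one | C=C(C)[C@H](O)Cc1c(OCOC)cc(OC)c(C(=O)/C=C/c2ccc(O)cc2)c1OCOC | intermediate
15 | (2E)-1-{2-hydroxy-3-[(2R)-2-hydroxy-3-methylbut-3-en-1-yl]-6-methoxy-4-(methoxymethoxy)phenyl}-3-(4-hydroxyphenyl)prop-2-en-1-one | C=C(C)[C@H](O)Cc1c(OCOC)cc(OC)c(C(=O)/C=C/c2ccc(O)cc2)c1O | intermediate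
16 | (2E)-1-{2,4-dihydroxy-3-[(2R)-2-hydroxy-3-methylbut-3-en-1-yl]-6-methoxyphenyl}-3-(4-hydroxyphenyl)prop-2-en-1-one | C=C(C)[C@H](O)Cc1c(O)cc(OC)c(C(=O)/C=C/c2ccc(O)cc2)c1O | target

Total step count: 7. Longest linear sequence: 7 (steps 1–7; the partners 3, 9 and 13 are purchased).

Steps most likely to fail

Step 6. The vinyl ketone may polymerise at the coupling temperature. The arylpalladium species may also attack the isopropenyl/allylic alcohol alkene with chain-walking, or phenoxide oxa-Michael addition may tie up the acceptor. The fallback sets out from 12. A rhodium(I)-catalysed 1,4-addition of Hayashi–Miyaura type with 4-hydroxyphenylboronic acid ([Rh(cod)OH]2, dioxane–H2O, rt) makes the same Cβ–aryl bond at the saturated level, is specific for the enone, and should give the dihydrochalcone F1. Dehydrogenation with DDQ (dioxane, rt) should run through the p-quinone methide of the 4-hydroxyphenyl ring and its tautomerisation to the conjugated E-enone. This comes back to the route at 14.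

Step 5. Three things may go wrong:
- The second metalation may stay incomplete in the presence of the alkoxide.
- The aryllithium may add 1,4 and start anionic oligomerisation of the acrylamide.
- The liberated hydroxylamine may add back to the enone during the quench.

The fallback sets out from 8 and builds the vinyl ketone by one-carbon homologation instead of direct acryloylation. The dilithio species 10 is quenched with N-methoxy-N-methylacetamide to give the methyl ketone F2. Its enolate (LiHMDS, 2.2 equiv, THF, −78 °C) is aminomethylated with Eschenmoser's salt to the storable Mannich base F3. Methyl iodide (Et2O, rt) gives the quaternary ammonium iodide F4. E1cB elimination with aq. NaHCO3–CH2Cl2 releases the vinyl ketone just before use and comes back to the route at 12.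

Step 7. The acid may drive 6-endo oxa-Michael closure of the freed 2′-OH to the flavanone. It may also cause ionisation of the allylic alcohol, protonation of the isopropenyl group with capture by a neighbouring phenol, or loss of material through incomplete cleavage of the 4′-O-MOM group. The fallback sets out from 14 and replaces Brønsted-acid solvolysis by a change of protecting group. TESOTf/2,2′-bipyridyl (CH2Cl2, 0 °C to rt) exchanges both aryl MOM acetals directly for silyl ethers and silylates the two free hydroxyl groups, giving the tetrakis(triethylsilyl) ether F5. Buffered fluoride (Et3N·3HF, THF, 0 °C) removes all four silyl groups under near-neutral conditions and comes back to the route at 16.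

Further compounds
F1 | step 6 | 1-{3-[(2R)-2-hydroxy-3-methylbut-3-en-1-yl]-6-methoxy-2,4-bis(methoxymethoxy)phenyl}-3-(4-hydroxyphenyl)propan-1-one | C=C(C)[C@H](O)Cc1c(OCOC)cc(OC)c(C(=O)CCc2ccc(O)cc2)c1OCOC
F2 | step 5 | 1-{3-[(2R)-2-hydroxy-3-methylbut-3-en-1-yl]-6-methoxy-2,4-bis(methoxymethoxy)phenyl}ethan-1-one | C=C(C)[C@H](O)Cc1c(OCOC)cc(OC)c(C(C)=O)c1OCOC
F3 | step 5 | 3-(dimethylamino)-1-{3-[(2R)-2-hydroxy-3-methylbut-3-en-1-yl]-6-methoxy-2,4-bis(methoxymethoxy)phenyl}propan-1-one | C=C(C)[C@H](O)Cc1c(OCOC)cc(OC)c(C(=O)CCN(C)C)c1OCOC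
F4 | step 5 | 3-{3-[(2R)-2-hydroxy-3-methylbut-3-en-1-yl]-6-methoxy-2,4-bis(methoxymethoxy)phenyl}-N,N,N-trimethyl-3-oxopropan-1-aminium iodide | C=C(C)[C@H](O)Cc1c(OCOC)cc(OC)c(C(=O)CC[N+](C)(C)C)c1OCOC.[I-]
F5 | step 7 | (2E)-1-{6-methoxy-3-[(2R)-3-methyl-2-(triethylsilyloxy)but-3-en-1-yl]-2,4-bis(triethylsilyloxy)phenyl}-3-[4-(triethylsilyloxy)phenyl]prop-2-en-1-one | C=C(C)[C@H](O[Si](CC)(CC)CC)Cc1c(O[Si](CC)(CC)CC)cc(OC)c(C(=O)/C=C/c2ccc(O[Si](CC)(CC)CC)cc2)c1O[Si](CC)(CC)CC
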